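The readings stem from a simulated flask with constants of no real substance; the scatter is artificial.

Of the X charged in the summer run, 92.3% was still not J at the last reading, at 5.00 d. Where does that leftover end up?

In J, as far as the listed steps go. X → Z and E + Z → E + J run one way and E comes back from each turn, so the end state holds the charge as J. The real question is how fast the flask gets there.

| flask | X | E | temperature | remark | time |
|---|---|---|---|---|---|
| spring | 0.65 M | 0.42 mM | 55 °C | run made earlier |  |
| summer | 0.65 M | 0.93 mM | 75 °C | run made earlier |  |
| midnight | 1.3 M | 0.62 mM | 55 °C | run made earlier |  |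
| alpha | 0.65 M | 0.62 mM | 75 °C |  | 6.0 d |
| zeta | 0.65 M | 0.62 mM | 60 °C |  | 6.0 d |
| delta | 0.65 M | 0.62 mM | 90 °C |  | 6.0 d |

| run | time / d | J / % |
|---|---|---|
| spring | 1.04 | 0 |
| spring | 2.50 | 0.9 |
| spring | 6.00 | 0.2 |
| spring | 15.0 | 2.2 |
| summer | 0.625 | 0 |
| summer | 1.67 | 1.6 |
| summer | 3.00 | 4.3 |
| summer | 5.00 | 7.7 |
| midnight | 1.04 | 0.6 |
| midnight | 2.50 | 0 |
| midnight | 6.00 | 1.5 |
| midnight | 15.0 | 1.4 |

(each reading ± 0.5 percentage points)

- what may be going on: E + Z -> E + J; X -> Z; 2 E <-> Q

- the flask with the highest amount of J, in percent of the X charged ("all alike" if they lie within 1.5 percentage points) (alpha / zeta / delta / all alike)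
- final J, as a percentage of the X charged, in alpha
- final J, as a percentage of the X charged, in zeta
- final J, as a percentage of the X charged, in delta

How fast, then?

The summer run shows a clear rise: J climbs from 1.6% to 7.7% of the charge between 1.67 d and 5.00 d. That gives 0.0183 d⁻¹, which I call the clearing pace, the fraction of the charge turned into J per day at 75 °C with 0.93 mM of E.

Can two noisy readings bear that?

The rise is 6.1 percentage points against a scatter of 0.5 points on each reading, so it can, as a reading and no better.

Does that line start at time zero?

No, it meets zero J at 0.797 d. This is a reading of the lag (induction period), and it fits J being made from Z, which has to build up first.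

Your figure for alpha?

Alpha stands at the summer temperature with 0.62 mM of E, less than the summer run's 0.93 mM. Pace and lag give 9.53% at 6.0 d, and I hold that figure with its risk on the high side.

And the other flasks?

The spring run rises at about 0.00147 d⁻¹ as a reading, lower than the clearing pace. The spring and summer runs differ in temperature and in E, but the pace differs by a factor of about 12.5 and E by 2.21, so I lay the larger part on heat. I rank delta first, then alpha, then zeta, and give no figure for delta or zeta.

The forecast reads the summer run as “slow X → Z followed by E-catalysed Z → J”. It gives 8.5% for alpha, 1.2% for zeta and 38% for delta, with delta on top. For alpha that is lower than my figure.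

The flasks give 8.14% in alpha, 1.23% in zeta and 29.2% in delta, so delta leads, 8.8 points under the forecast's figure.

    E + Z → E + J (k = 53.0 M⁻¹ h⁻¹, Ea = 60.0 kJ mol⁻¹)
    X → Z (k = 0.0149 h⁻¹, Ea = 114 kJ mol⁻¹)
    2 E ⇌ Q (K = 2.57 × 10⁵ M⁻¹, k = 78.5 M⁻¹ h⁻¹, Ea = 74.0 kJ mol⁻¹, ΔH = 8.00 kJ mol⁻¹)
    (constants at 90 °C)

In alpha at 6.00 d, Z is made 2.99 times as fast as it is used up, each step taken net, and the flask holds 65.6% of the charge as X, 26.3% as Z and 8.14% as J. Over the second half of alpha, J climbs at 0.0155 d⁻¹, less than the clearing pace of 0.0183 d⁻¹. For the same alpha mixture read at 40 h, pace and lag give 1.59%, and that flask holds 1.54% of J.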